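**Plan**

1. Retrosynthesis first cuts C11=C12 and C11'=C12' (two Wittig reactions on the C10 trienedial 46), then in each end group the C7–C11 chain (HWE, vinyl Grignard, phosphonium salt) and the bond from the exocyclic CH2 on C2/C2' to the side-chain alkene (Negishi coupling).
2. Each carbocycle is then opened by a retro-[3,3] step. Ring B holds the unit C5'(Me)=C4'H–C3'H2–C2'H–CH2(exocyclic), a γ,δ-unsaturated carbonyl retron once that exocyclic carbon is raised to a carboxyl; this leads back to the six-membered lactone 11, whose ring oxygen joins the carboxyl carbon to the vinyl-bearing carbinol C5'.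
3. Forward: half ester 2 → acid chloride 3 (one stock for both series) → Evans acetal alkylation (C7/C7' carried as a dimethyl acetal) → ketone → Grignard addition and lactonisation → Ireland–Claisen ring contraction, which closes ring B (step 8) and, in the mirror series, ring A (step 22) → side chains → C20 phosphonium salts 26 and 45 → C20 + C10 → C30 aldehyde 47 → C30 + C20 → C50.
4. Stereochemistry: C6' and C6 come from (R)- and (S)-4-benzyloxazolidinone. The carbinol carbon is set by Felkin–Anh addition (vinyl to the methyl ketone for ring B, methyl to the vinyl ketone for ring A), so both lactones have the same carbinol configuration. C2' and C2 arise by chirality transfer from that carbinol through the boat transition state, giving the 2',6'-trans ring B and the 2,6-cis ring A. The alkenes are E from carboalumination, HWE, the allylic transposition and final isomerisation.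

Key step: step 8

Remark: carotenoid locants are used throughout (ring A = C1–C6 with the prenyl group on C2, ring B = C1'–C6' with the hydroxyprenyl group on C2', C7/C7' = first chain carbon); the C10 dialdehyde 46 is assumed to be purchasable.

Step 1
Reactants: 1 3,3-dimethylglutaric anhydride
Product: 2 5-methoxy-3,3-dimethyl-5-oxopentanoic acid
Conditions: MeOH, reflux
Reagents that add atoms: methanol CO
Why: Alcoholysis of a cyclic anhydride; the two carbonyl groups are equivalent, so a single half ester should form.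

Step 2
Reactants: 2 half ester
Product: 3 methyl 5-chloro-3,3-dimethyl-5-oxopentanoate
Conditions: (COCl)2, DMF (cat.), CH2Cl2, 0 °C → rt; evaporation, bulb-to-bulb distillation
Reagents that add atoms: oxalyl chloride O=C(Cl)C(Cl)=O
Why: Acid chloride formation with oxalyl chloride under DMF catalysis (Vilsmeier-type activation) should leave the methyl ester alone and give a distillable acid chloride that serves as one stock for both enantiomeric series.

Step 3
Reactants: 3 acid chloride; 4 (4R)-4-benzyl-1,3-oxazolidin-2-one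
Product: 5 methyl 5-[(4R)-4-benzyl-2-oxo-1,3-oxazolidin-3-yl]-3,3-dimethyl-5-oxopentanoate
Conditions: Et3N, 4-dimethylaminopyridine (10 mol %), CH2Cl2, 0 °C → rt
Reagents that add atoms: none
Why: N-acylation of the Evans oxazolidinone by the acid chloride under nucleophilic catalysis; the acid chloride is far more electrophilic than the methyl ester, so only the imide should form.

Step 4
Reactants: 5 imide
Product: 7 methyl (4S)-4-{[(4R)-4-benzyl-2-oxo-1,3-oxazolidin-3-yl]carbonyl}-5,5-dimethoxy-3,3-dimethylpentanoate, via trichlorotitanium enolate 6 (not isolated)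
Conditions: TiCl4, iPr2NEt, CH2Cl2, 0 °C; then HC(OMe)3, 0 °C
Reagents that add atoms: trimethyl orthoformate COC(OC)OC
Why: Evans alkylation of the chelated (Z)-titanium enolate with the dimethoxycarbenium ion from the orthoformate; the electrophile should enter anti to the benzyl group, which sets C6' and installs C7' at the aldehyde oxidation level.

Step 5
Reactants: 7 acetal imide
Product: 8 methyl (4S)-4-[(ethylsulfanyl)carbonyl]-5,5-dimethoxy-3,3-dimethylpentanoate
Conditions: EtSLi (EtSH, n-BuLi), THF, 0 °C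
Reagents that add atoms: ethanethiol CCS
Why: Thiolate transacylation of the N-acyloxazolidinone (exocyclic cleavage) should give the thioester and return the auxiliary without touching the α-stereocentre.

Step 6
Reactants: 8 thioester
Product: 9 methyl (4S)-4-(dimethoxymethyl)-3,3-dimethyl-5-oxohexanoate
Conditions: Me2CuLi (MeLi, CuI), Et2O, −78 → −30 °C
Reagents that add atoms: lithium dimethylcuprate [Li+].C[Cu-]C
Why: Thioester-to-ketone acyl substitution with a Gilman cuprate, which stops at the ketone and should leave the methyl ester and the acetal alone.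

Step 7
Reactants: 9 methyl ketone
Product: 11 (5R,6R)-5-(dimethoxymethyl)-6-ethenyl-4,4,6-trimethyloxan-2-one, via hydroxy ester alkoxide 10 (not isolated)
Conditions: CH2=CHMgBr, CeCl3, THF, −78 °C → rt
Reagents that add atoms: vinylmagnesium bromide C=C[Mg]Br
Why: Organocerium 1,2-addition under Felkin–Anh control (nucleophile anti to the tert-alkyl group on C6', the same face as the β-alkoxy chelate model) should set C5' with the vinyl group cis to the acetal substituent, and the tertiary alkoxide then closes the δ-lactone on the methyl ester.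

Step 8
Reactants: 11 lactone (ring B series)
Product: 14 [(1S,5S)-5-(dimethoxymethyl)-4,6,6-trimethylcyclohex-3-en-1-yl]methanol, via silyl ketene acetal 12 (not isolated), via trimethylsilyl ester 13 (not isolated)
Conditions: LiN(iPr)2, Me3SiCl–Et3N, THF, −78 °C → rt; PhMe, 100 °C; then LiAlH4, THF, 0 °C
Reagents that add atoms: none
Why: LiN(iPr)2 removes an α-proton at C2' and the enolate is silylated in situ to ketene acetal 12, an allyl vinyl ether whose ring oxygen links the tertiary allylic carbon C5' to the enol carbon; on heating, a concerted suprafacial [3,3] shift (Ireland–Claisen rearrangement) should form the C2'–C3' σ bond and the C4'=C5' double bond while C5'–O breaks, and LiAlH4 then reduces silyl ester 13 to the primary alcohol. The closest known reaction type is the Ireland–Claisen ring contraction of 6-alkenyl δ-lactones and dioxanones to cyclohexene and dihydropyran carboxylates. Ring B closes as a six-membered carbocycle by contraction of the six-membered lactone through a boat-like, bicyclo[2.2.2]-type transition state, the only geometry in which the vinyl terminus reaches C2'. The new stereocentre C2' is set by chirality transfer from the carbinol carbon C5' (which becomes sp2): the new bond forms on the lactone face that carries the vinyl group, and because the acetal substituent on C6' is cis to that vinyl group, the carboxyl-derived carbon on C2' ends up trans to it. The step needs deprotonation at C2' only and silylation faster than enolate fragmentation; C6' carries no acidifying group, Me3SiCl is present during deprotonation, and the ring size enforces the endocyclic (Z) alkene.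

Step 9
Reactants: 14 alcohol
Product: 15 (4S,6S)-6-(dimethoxymethyl)-4-(iodomethyl)-1,5,5-trimethylcyclohex-1-ene
Conditions: I2, PPh3, imidazole, CH2Cl2, 0 °C
Reagents that add atoms: iodine II
Why: Appel-type iodination by displacement of the alkoxyphosphonium ion at the primary carbon; imidazole buffers the acetal.

Step 10
Reactants: 16 prop-2-yn-1-ol
Product: 18 (2E)-3-iodo-2-methylprop-2-en-1-ol, via alkenylalane 17 (not isolated)
Conditions: AlMe3, Cp2ZrCl2 (25 mol %), CH2Cl2, 0 °C → rt; then I2, THF, −30 °C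
Reagents that add atoms: trimethylaluminium C[Al](C)C; iodine II
Why: Negishi zirconium-catalysed carboalumination adds Me–Al syn across the alkyne with aluminium at the terminus, and iodinolysis with retention should give the (E)-iodoalkene.

Step 11
Reactants: 18 iodoalkenol
Product: 19 tert-butyl{[(2E)-3-iodo-2-methylprop-2-en-1-yl]oxy}diphenylsilane
Conditions: t-BuPh2SiCl, imidazole, CH2Cl2, rt
Reagents that add atoms: tert-butyl(chloro)diphenylsilane CC(C)(C)[Si](Cl)(c1ccccc1)c1ccccc1
Why: Silyl ether formation; this silyl group should survive the acid of steps 13 and 16 and the Grignard and Wittig steps.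

Step 12
Reactants: 15 iodide; 19 alkenyl iodide
Product: 22 tert-butyl({(2E)-4-[(1R,5S)-5-(dimethoxymethyl)-4,6,6-trimethylcyclohex-3-en-1-yl]-2-methylbut-2-en-1-yl}oxy)diphenylsilane, via alkyllithium 20 (not isolated), via alkylzinc chloride 21 (not isolated)
Conditions: t-BuLi, Et2O, −78 °C; ZnCl2, THF, −78 °C → rt; then 19, Pd(PPh3)4 (5 mol %), rt
Reagents that add atoms: none
Why: Negishi sp3–sp2 cross-coupling (iodine–lithium exchange, transmetalation to zinc, Pd-catalysed coupling) should join the side chain with retention of the (E)-alkenyl geometry and without touching C2'.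

Step 13
Reactants: 22 acetal
Product: 23 (1S,5R)-5-{(2E)-4-[tert-butyl(diphenyl)silyl]oxy-3-methylbut-2-en-1-yl}-2,6,6-trimethylcyclohex-2-ene-1-carbaldehyde
Conditions: (CO2H)2 (cat.), THF–H2O, rt → 40 °C
Reagents that add atoms: water O
Why: Acid-catalysed acetal hydrolysis under mild conditions that should spare the silyl ether and leave the hindered, non-conjugated aldehyde configurationally intact at C6'.

Step 14
Reactants: 23 aldehyde
Product: 24 (3E)-4-[(1S,5R)-5-{(2E)-4-[tert-butyl(diphenyl)silyl]oxy-3-methylbut-2-en-1-yl}-2,6,6-trimethylcyclohex-2-en-1-yl]but-3-en-2-one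
Conditions: (EtO)2P(O)CH2C(O)CH3, LiCl, iPr2NEt, MeCN, rt
Reagents that add atoms: diethyl (2-oxopropyl)phosphonate CCOP(=O)(CC(C)=O)OCC
Why: Horner–Wadsworth–Emmons olefination under Masamune–Roush conditions should give the (E)-enone (C7'=C8') without a strong base near the epimerisable C6'.

Step 15
Reactants: 24 enone
Product: 25 (1E)-1-[(1S,5R)-5-{(2E)-4-[tert-butyl(diphenyl)silyl]oxy-3-methylbut-2-en-1-yl}-2,6,6-trimethylcyclohex-2-en-1-yl]-3-methylpenta-1,4-dien-3-ol (both C9' epimers)
Conditions: CH2=CHMgBr, THF, −78 → −30 °C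
Reagents that add atoms: vinylmagnesium bromide C=C[Mg]Br
Why: Grignard 1,2-addition to the enone carbonyl as in the vinyl-ionol synthesis; both C9' epimers serve because that centre is lost in step 16.

Step 16
Reactants: 25 vinyl carbinol
Product: 26 {(2E,4E)-5-[(1S,5R)-5-{(2E)-4-[tert-butyl(diphenyl)silyl]oxy-3-methylbut-2-en-1-yl}-2,6,6-trimethylcyclohex-2-en-1-yl]-3-methylpenta-2,4-dien-1-yl}triphenylphosphonium bromide
Conditions: Ph3P·HBr, CH2Cl2–MeOH, rt
Reagents that add atoms: triphenylphosphine hydrobromide [Br-].c1ccc(cc1)[PH+](c1ccccc1)c1ccccc1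
Why: Allylic transposition: ionisation of the tertiary bis-allylic alcohol and attack of PPh3 at the primary terminus should give the allylic phosphonium salt with the thermodynamic (E)-C9'=C10' bond.

Step 17
Reactants: 3 acid chloride; 27 (4S)-4-benzyl-1,3-oxazolidin-2-one
Product: 28 methyl 5-[(4S)-4-benzyl-2-oxo-1,3-oxazolidin-3-yl]-3,3-dimethyl-5-oxopentanoate
Conditions: Et3N, 4-dimethylaminopyridine (10 mol %), CH2Cl2, 0 °C → rt
Reagents that add atoms: none
Why: N-acylation of the enantiomeric Evans oxazolidinone by the same acid chloride, as in step 3.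

Step 18
Reactants: 28 imide
Product: 30 methyl (4R)-4-{[(4S)-4-benzyl-2-oxo-1,3-oxazolidin-3-yl]carbonyl}-5,5-dimethoxy-3,3-dimethylpentanoate, via trichlorotitanium enolate 29 (not isolated)
Conditions: TiCl4, iPr2NEt, CH2Cl2, 0 °C; then HC(OMe)3, 0 °C
Reagents that add atoms: trimethyl orthoformate COC(OC)OC
Why: Evans alkylation of the chelated (Z)-titanium enolate anti to the benzyl group, which with the (S)-auxiliary should set C6 in the sense opposite to C6'.

Step 19
Reactants: 30 acetal imide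
Product: 31 methyl (4R)-4-[(ethylsulfanyl)carbonyl]-5,5-dimethoxy-3,3-dimethylpentanoate
Conditions: EtSLi (EtSH, n-BuLi), THF, 0 °C
Reagents that add atoms: ethanethiol CCS
Why: Thiolate transacylation of the N-acyloxazolidinone, as in step 5.

Step 20
Reactants: 31 thioester
Product: 32 methyl (4R)-4-(dimethoxymethyl)-3,3-dimethyl-5-oxohept-6-enoate
Conditions: CH2=CHSnBu3, Pd2(dba)3 (2.5 mol %), P(2-furyl)3, CuOP(O)Ph2, THF, rt
Reagents that add atoms: tributyl(vinyl)stannane C=C[Sn](CCCC)(CCCC)CCCC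
Why: Liebeskind–Srogl coupling transfers the acyl group from sulfur to the vinylstannane under neutral conditions, so the α-stereocentre and the enone product should survive.

Step 21
Reactants: 32 vinyl ketone
Product: 34 (5S,6R)-5-(dimethoxymethyl)-6-ethenyl-4,4,6-trimethyloxan-2-one, via hydroxy ester alkoxide 33 (not isolated)
Conditions: MeMgBr, CeCl3, THF, −78 °C → rt
Reagents that add atoms: methylmagnesium bromide C[Mg]Br
Why: Organocerium 1,2-addition (no conjugate addition) with the same Felkin–Anh sense as step 7; since methyl and vinyl have exchanged roles in the enantiomeric series, C5 should have the same configuration as C5' in 11 with the vinyl group trans to the acetal substituent, and lactonisation follows as before.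

Step 22
Reactants: 34 lactone (ring A series)
Product: 37 [(1S,5R)-5-(dimethoxymethyl)-4,6,6-trimethylcyclohex-3-en-1-yl]methanol, via silyl ketene acetal 35 (not isolated), via trimethylsilyl ester 36 (not isolated)
Conditions: LiN(iPr)2, Me3SiCl–Et3N, THF, −78 °C → rt; PhMe, 100 °C; then LiAlH4, THF, 0 °C
Reagents that add atoms: none
Why: Ireland–Claisen ring contraction through the boat transition state as in step 8, closing ring A; the C5 configuration is transferred to C2, and the trans-disposed vinyl and C6 substituents of 34 should give the 2,6-cis ring.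

Step 23
Reactants: 37 alcohol
Product: 38 (4S,6R)-6-(dimethoxymethyl)-4-(iodomethyl)-1,5,5-trimethylcyclohex-1-ene
Conditions: I2, PPh3, imidazole, CH2Cl2, 0 °C
Reagents that add atoms: iodine II
Why: Appel-type iodination of the primary alcohol; fast conversion under imidazole buffering should forestall attack of the cis hydroxyl on the acetal.

Step 24
Reactants: 38 iodide
Product: 41 (4S,6R)-6-(dimethoxymethyl)-1,5,5-trimethyl-4-(3-methylbut-2-en-1-yl)cyclohex-1-ene, via alkyllithium 39 (not isolated), via alkylzinc chloride 40 (not isolated)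
Conditions: t-BuLi, Et2O, −78 °C; ZnCl2, THF, −78 °C → rt; then Me2C=CHBr, Pd(PPh3)4 (5 mol %), 50 °C
Reagents that add atoms: 1-bromo-2-methylprop-1-ene CC(C)=CBr
Why: Negishi sp3–sp2 cross-coupling should complete the prenyl group on C2.

Step 25
Reactants: 41 acetal
Product: 42 (1R,5S)-2,6,6-trimethyl-5-(3-methylbut-2-en-1-yl)cyclohex-2-ene-1-carbaldehyde
Conditions: (CO2H)2 (cat.), THF–H2O, rt → 40 °C
Reagents that add atoms: water O
Why: Mild acid-catalysed acetal hydrolysis, which should leave both trisubstituted alkenes and the C6 configuration untouched.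

Step 26
Reactants: 42 aldehyde
Product: 43 (3E)-4-[(1R,5S)-2,6,6-trimethyl-5-(3-methylbut-2-en-1-yl)cyclohex-2-en-1-yl]but-3-en-2-one
Conditions: (EtO)2P(O)CH2C(O)CH3, LiCl, iPr2NEt, MeCN, rt
Reagents that add atoms: diethyl (2-oxopropyl)phosphonate CCOP(=O)(CC(C)=O)OCC
Why: Horner–Wadsworth–Emmons olefination (Masamune–Roush conditions) should give the (E)-enone.

Step 27
Reactants: 43 enone
Product: 44 (1E)-3-methyl-1-[(1R,5S)-2,6,6-trimethyl-5-(3-methylbut-2-en-1-yl)cyclohex-2-en-1-yl]penta-1,4-dien-3-ol (both C9 epimers)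
Conditions: CH2=CHMgBr, THF, −78 → −30 °C
Reagents that add atoms: vinylmagnesium bromide C=C[Mg]Br
Why: Grignard 1,2-addition to the enone carbonyl; the new carbinol centre is lost in step 28.

Step 28
Reactants: 44 vinyl carbinol
Product: 45 {(2E,4E)-3-methyl-5-[(1R,5S)-2,6,6-trimethyl-5-(3-methylbut-2-en-1-yl)cyclohex-2-en-1-yl]penta-2,4-dien-1-yl}triphenylphosphonium bromide
Conditions: Ph3P·HBr, CH2Cl2–MeOH, rt
Reagents that add atoms: triphenylphosphine hydrobromide [Br-].c1ccc(cc1)[PH+](c1ccccc1)c1ccccc1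
Why: Allylic transposition of the tertiary bis-allylic alcohol to the primary allylic phosphonium salt, as in step 16.

Step 29
Reactants: 45 ring A phosphonium salt; 46 (2E,4E,6E)-2,7-dimethylocta-2,4,6-trienedial (3 equiv)
Product: 47 (2E,4E,6E,8E,10E,12E)-2,7,11-trimethyl-13-[(1R,5S)-2,6,6-trimethyl-5-(3-methylbut-2-en-1-yl)cyclohex-2-en-1-yl]trideca-2,4,6,8,10,12-hexaenal
Conditions: 1,2-epoxybutane, EtOH, 70 °C; then I2 (cat.), CH2Cl2, rt
Reagents that add atoms: none
Why: Wittig olefination of the allylic ylide (epoxide as HBr acceptor) forms C11=C12; excess dialdehyde should secure mono-olefination and iodine-catalysed isomerisation should bring the new bond to E.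

Step 30
Reactants: 47 C30 aldehyde; 26 ring B phosphonium salt
Product: 48 tert-butyldiphenylsilyl ether of 49 at the primary hydroxyl
Conditions: 1,2-epoxybutane, EtOH, 70 °C; then I2 (cat.), hexane, rt
Reagents that add atoms: none
Why: Second Wittig olefination forms C11'=C12' and completes the C50 chain; isomerisation should give the all-E polyene.

Step 31
Reactants: 48 silyl ether
Product: 49 all-E-(2S,6R,2'R,6'S)-2'-[(2E)-4-hydroxy-3-methylbut-2-en-1-yl]-2-(3-methylbut-2-en-1-yl)-ε,ε-carotene (CNP0304855.1)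
Conditions: Bu4NF, AcOH, THF, 0 °C → rt, dark, argon
Reagents that add atoms: none
Why: Fluoride cleavage of the silyl ether under buffered conditions that should leave the polyene untouched.

**Compound list**

1 | 3,3-dimethylglutaric anhydride | O=C1CC(C)(C)CC(=O)O1 | starting material
2 | 5-methoxy-3,3-dimethyl-5-oxopentanoic acid | COC(=O)CC(C)(C)CC(=O)O | intermediate
3 | methyl 5-chloro-3,3-dimethyl-5-oxopentanoate | COC(=O)CC(C)(C)CC(=O)Cl | intermediate
4 | (4R)-4-benzyl-1,3-oxazolidin-2-one | O=C1N[C@H](Cc2ccccc2)CO1 | starting material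
5 | methyl 5-[(4R)-4-benzyl-2-oxo-1,3-oxazolidin-3-yl]-3,3-dimethyl-5-oxopentanoate | COC(=O)CC(C)(C)CC(=O)N1[C@H](Cc2ccccc2)COC1=O | intermediate
6 | trichlorotitanium (Z)-enolate of 5 | COC(=O)CC(C)(C)/C=C(\O[Ti](Cl)(Cl)Cl)N1[C@H](Cc2ccccc2)COC1=O | intermediate (not isolated)
7 | methyl (4S)-4-{[(4R)-4-benzyl-2-oxo-1,3-oxazolidin-3-yl]carbonyl}-5,5-dimethoxy-3,3-dimethylpentanoate | COC(=O)CC(C)(C)[C@@H](C(OC)OC)C(=O)N1[C@H](Cc2ccccc2)COC1=O | intermediate
8 | methyl (4S)-4-[(ethylsulfanyl)carbonyl]-5,5-dimethoxy-3,3-dimethylpentanoate | COC(=O)CC(C)(C)[C@@H](C(OC)OC)C(=O)SCC | intermediate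
9 | methyl (4S)-4-(dimethoxymethyl)-3,3-dimethyl-5-oxohexanoate | COC(=O)CC(C)(C)[C@@H](C(OC)OC)C(C)=O | intermediate
10 | methyl (4R,5R)-4-(dimethoxymethyl)-5-hydroxy-3,3,5-trimethylhept-6-enoate (formed as its alkoxide) | COC(=O)CC(C)(C)[C@@H](C(OC)OC)[C@](C)(O)C=C | intermediate (not isolated)
11 | (5R,6R)-5-(dimethoxymethyl)-6-ethenyl-4,4,6-trimethyloxan-2-one (acetal group cis to vinyl) | O=C1CC(C)(C)[C@@H](C(OC)OC)[C@@](C)(C=C)O1 | intermediate
12 | trimethyl{[(2R,3R)-3-(dimethoxymethyl)-2-ethenyl-2,4,4-trimethyl-3,4-dihydro-2H-pyran-6-yl]oxy}silane | C[Si](C)(C)OC1=CC(C)(C)[C@@H](C(OC)OC)[C@@](C)(C=C)O1 | intermediate (not isolated)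
13 | trimethylsilyl (1S,5S)-5-(dimethoxymethyl)-4,6,6-trimethylcyclohex-3-ene-1-carboxylate | C[Si](C)(C)OC(=O)[C@H]1CC=C(C)[C@H](C(OC)OC)C1(C)C | intermediate (not isolated)
14 | [(1S,5S)-5-(dimethoxymethyl)-4,6,6-trimethylcyclohex-3-en-1-yl]methanol (1,5-trans) | OC[C@H]1CC=C(C)[C@H](C(OC)OC)C1(C)C | intermediate
15 | (4S,6S)-6-(dimethoxymethyl)-4-(iodomethyl)-1,5,5-trimethylcyclohex-1-ene | IC[C@H]1CC=C(C)[C@H](C(OC)OC)C1(C)C | intermediate
16 | prop-2-yn-1-ol | C#CCO | starting material
17 | dimethyl[(1E)-2-methyl-3-(dimethylalumanyloxy)prop-1-en-1-yl]alumane | C[Al](C)/C=C(\C)CO[Al](C)C | intermediate (not isolated)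
18 | (2E)-3-iodo-2-methylprop-2-en-1-ol | OC/C(C)=C/I | intermediate
19 | tert-butyl{[(2E)-3-iodo-2-methylprop-2-en-1-yl]oxy}diphenylsilane | CC(C)(C)[Si](OC/C(C)=C/I)(c1ccccc1)c1ccccc1 | intermediate
20 | {[(1S,5S)-5-(dimethoxymethyl)-4,6,6-trimethylcyclohex-3-en-1-yl]methyl}lithium | [Li]C[C@H]1CC=C(C)[C@H](C(OC)OC)C1(C)C | intermediate (not isolated)
21 | chloro{[(1S,5S)-5-(dimethoxymethyl)-4,6,6-trimethylcyclohex-3-en-1-yl]methyl}zinc | Cl[Zn]C[C@H]1CC=C(C)[C@H](C(OC)OC)C1(C)C | intermediate (not isolated)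
22 | tert-butyl({(2E)-4-[(1R,5S)-5-(dimethoxymethyl)-4,6,6-trimethylcyclohex-3-en-1-yl]-2-methylbut-2-en-1-yl}oxy)diphenylsilane | CC(C)(C)[Si](OC/C(C)=C/C[C@H]1CC=C(C)[C@H](C(OC)OC)C1(C)C)(c1ccccc1)c1ccccc1 | intermediate
23 | (1S,5R)-5-{(2E)-4-[tert-butyl(diphenyl)silyl]oxy-3-methylbut-2-en-1-yl}-2,6,6-trimethylcyclohex-2-ene-1-carbaldehyde | CC(C)(C)[Si](OC/C(C)=C/C[C@H]1CC=C(C)[C@H](C=O)C1(C)C)(c1ccccc1)c1ccccc1 | intermediate
24 | (3E)-4-[(1S,5R)-5-{(2E)-4-[tert-butyl(diphenyl)silyl]oxy-3-methylbut-2-en-1-yl}-2,6,6-trimethylcyclohex-2-en-1-yl]but-3-en-2-one | CC(=O)/C=C/[C@H]1C(C)=CC[C@H](C/C=C(\C)CO[Si](c2ccccc2)(c2ccccc2)C(C)(C)C)C1(C)C | intermediate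
25 | (1E)-1-[(1S,5R)-5-{(2E)-4-[tert-butyl(diphenyl)silyl]oxy-3-methylbut-2-en-1-yl}-2,6,6-trimethylcyclohex-2-en-1-yl]-3-methylpenta-1,4-dien-3-ol (both C3 epimers) | C=CC(C)(O)/C=C/[C@H]1C(C)=CC[C@H](C/C=C(\C)CO[Si](c2ccccc2)(c2ccccc2)C(C)(C)C)C1(C)C | intermediate
26 | {(2E,4E)-5-[(1S,5R)-5-{(2E)-4-[tert-butyl(diphenyl)silyl]oxy-3-methylbut-2-en-1-yl}-2,6,6-trimethylcyclohex-2-en-1-yl]-3-methylpenta-2,4-dien-1-yl}triphenylphosphonium bromide | c1ccccc1[P+](c1ccccc1)(c1ccccc1)C/C=C(C)/C=C/[C@H]1C(C)=CC[C@H](C/C=C(\C)CO[Si](c2ccccc2)(c2ccccc2)C(C)(C)C)C1(C)C.[Br-] | intermediate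
27 | (4S)-4-benzyl-1,3-oxazolidin-2-one | O=C1N[C@@H](Cc2ccccc2)CO1 | starting material
28 | methyl 5-[(4S)-4-benzyl-2-oxo-1,3-oxazolidin-3-yl]-3,3-dimethyl-5-oxopentanoate | COC(=O)CC(C)(C)CC(=O)N1[C@@H](Cc2ccccc2)COC1=O | intermediate
29 | trichlorotitanium (Z)-enolate of 28 | COC(=O)CC(C)(C)/C=C(\O[Ti](Cl)(Cl)Cl)N1[C@@H](Cc2ccccc2)COC1=O | intermediate (not isolated)
30 | methyl (4R)-4-{[(4S)-4-benzyl-2-oxo-1,3-oxazolidin-3-yl]carbonyl}-5,5-dimethoxy-3,3-dimethylpentanoate | COC(=O)CC(C)(C)[C@H](C(OC)OC)C(=O)N1[C@@H](Cc2ccccc2)COC1=O | intermediate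
31 | methyl (4R)-4-[(ethylsulfanyl)carbonyl]-5,5-dimethoxy-3,3-dimethylpentanoate | COC(=O)CC(C)(C)[C@H](C(OC)OC)C(=O)SCC | intermediate
32 | methyl (4R)-4-(dimethoxymethyl)-3,3-dimethyl-5-oxohept-6-enoate | COC(=O)CC(C)(C)[C@H](C(OC)OC)C(=O)C=C | intermediate
33 | methyl (4S,5R)-4-(dimethoxymethyl)-5-hydroxy-3,3,5-trimethylhept-6-enoate (formed as its alkoxide) | COC(=O)CC(C)(C)[C@H](C(OC)OC)[C@](C)(O)C=C | intermediate (not isolated)
34 | (5S,6R)-5-(dimethoxymethyl)-6-ethenyl-4,4,6-trimethyloxan-2-one (acetal group trans to vinyl) | O=C1CC(C)(C)[C@H](C(OC)OC)[C@@](C)(C=C)O1 | intermediate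
35 | trimethyl{[(2R,3S)-3-(dimethoxymethyl)-2-ethenyl-2,4,4-trimethyl-3,4-dihydro-2H-pyran-6-yl]oxy}silane | C[Si](C)(C)OC1=CC(C)(C)[C@H](C(OC)OC)[C@@](C)(C=C)O1 | intermediate (not isolated)
36 | trimethylsilyl (1S,5R)-5-(dimethoxymethyl)-4,6,6-trimethylcyclohex-3-ene-1-carboxylate | C[Si](C)(C)OC(=O)[C@H]1CC=C(C)[C@@H](C(OC)OC)C1(C)C | intermediate (not isolated)
37 | [(1S,5R)-5-(dimethoxymethyl)-4,6,6-trimethylcyclohex-3-en-1-yl]methanol (1,5-cis) | OC[C@H]1CC=C(C)[C@@H](C(OC)OC)C1(C)C | intermediate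
38 | (4S,6R)-6-(dimethoxymethyl)-4-(iodomethyl)-1,5,5-trimethylcyclohex-1-ene | IC[C@H]1CC=C(C)[C@@H](C(OC)OC)C1(C)C | intermediate
39 | {[(1S,5R)-5-(dimethoxymethyl)-4,6,6-trimethylcyclohex-3-en-1-yl]methyl}lithium | [Li]C[C@H]1CC=C(C)[C@@H](C(OC)OC)C1(C)C | intermediate (not isolated)
40 | chloro{[(1S,5R)-5-(dimethoxymethyl)-4,6,6-trimethylcyclohex-3-en-1-yl]methyl}zinc | Cl[Zn]C[C@H]1CC=C(C)[C@@H](C(OC)OC)C1(C)C | intermediate (not isolated)
41 | (4S,6R)-6-(dimethoxymethyl)-1,5,5-trimethyl-4-(3-methylbut-2-en-1-yl)cyclohex-1-ene | CC(C)=CC[C@H]1CC=C(C)[C@@H](C(OC)OC)C1(C)C | intermediate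
42 | (1R,5S)-2,6,6-trimethyl-5-(3-methylbut-2-en-1-yl)cyclohex-2-ene-1-carbaldehyde | CC(C)=CC[C@H]1CC=C(C)[C@@H](C=O)C1(C)C | intermediate
43 | (3E)-4-[(1R,5S)-2,6,6-trimethyl-5-(3-methylbut-2-en-1-yl)cyclohex-2-en-1-yl]but-3-en-2-one | CC(C)=CC[C@H]1CC=C(C)[C@@H](/C=C/C(C)=O)C1(C)C | intermediate
44 | (1E)-3-methyl-1-[(1R,5S)-2,6,6-trimethyl-5-(3-methylbut-2-en-1-yl)cyclohex-2-en-1-yl]penta-1,4-dien-3-ol (both C3 epimers) | CC(C)=CC[C@H]1CC=C(C)[C@@H](/C=C/C(C)(O)C=C)C1(C)C | intermediate
45 | {(2E,4E)-3-methyl-5-[(1R,5S)-2,6,6-trimethyl-5-(3-methylbut-2-en-1-yl)cyclohex-2-en-1-yl]penta-2,4-dien-1-yl}triphenylphosphonium bromide | CC(C)=CC[C@H]1CC=C(C)[C@@H](/C=C/C(C)=C/C[P+](c2ccccc2)(c2ccccc2)c2ccccc2)C1(C)C.[Br-] | intermediate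
46 | (2E,4E,6E)-2,7-dimethylocta-2,4,6-trienedial | O=C/C(C)=C/C=C/C=C(C)/C=O | starting material
47 | (2E,4E,6E,8E,10E,12E)-2,7,11-trimethyl-13-[(1R,5S)-2,6,6-trimethyl-5-(3-methylbut-2-en-1-yl)cyclohex-2-en-1-yl]trideca-2,4,6,8,10,12-hexaenal | CC(C)=CC[C@H]1CC=C(C)[C@@H](/C=C/C(C)=C/C=C/C(C)=C/C=C/C=C(C)/C=O)C1(C)C | intermediate
48 | tert-butyldiphenylsilyl ether of 49 at the primary hydroxyl | CC(C)=CC[C@H]1CC=C(C)[C@@H](/C=C/C(C)=C/C=C/C(C)=C/C=C/C=C(C)/C=C/C=C(C)/C=C/[C@H]2C(C)=CC[C@H](C/C=C(\C)CO[Si](c3ccccc3)(c3ccccc3)C(C)(C)C)C2(C)C)C1(C)C | intermediate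
49 | all-E-(2S,6R,2'R,6'S)-2'-[(2E)-4-hydroxy-3-methylbut-2-en-1-yl]-2-(3-methylbut-2-en-1-yl)-ε,ε-carotene (CNP0304855.1) | CC(C)=CC[C@H]1CC=C(C)[C@@H](/C=C/C(C)=C/C=C/C(C)=C/C=C/C=C(C)/C=C/C=C(C)/C=C/[C@H]2C(C)=CC[C@H](C/C=C(\C)CO)C2(C)C)C1(C)C | target

**Step count and risks**

Total step count: 31. Longest linear sequence: 17 steps (1, 2, 17–28, 29, 30, 31).

The three steps most likely to fail:

Step 8. The silyl ketene acetal may not reach the crowded boat geometry, or the lactone enolate may fragment before it is silylated, so that no ring-contracted product forms. The fallback closes ring B by olefin metathesis instead; it sets out from 9 and returns at 14. Ketone 9 is methylenated with Ph3P=CH2 to methyl (4S)-4-(dimethoxymethyl)-3,3,5-trimethylhex-5-enoate F1. Its ester enolate (LiN(iPr)2) is allylated with allyl bromide to methyl 2-allyl-4-(dimethoxymethyl)-3,3,5-trimethylhex-5-enoate F2 (both C2 epimers). Ring-closing metathesis with the second-generation Grubbs catalyst closes C4'=C5' to methyl (5S)-5-(dimethoxymethyl)-4,6,6-trimethylcyclohex-3-ene-1-carboxylate F3. Equilibration at C1 with NaOMe (the trans ester is expected to be favoured) and LiAlH4 reduction should give 14, to be separated from the cis alcohol [(1R,5S)-5-(dimethoxymethyl)-4,6,6-trimethylcyclohex-3-en-1-yl]methanol F4.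

Step 5. Thiolate attack at the very crowded exocyclic carbonyl may be too slow, and opening of the oxazolidinone ring may compete. The fallback replaces direct transacylation by hydrolysis and re-activation; it sets out from 7 and returns at 8. Lithium hydroperoxide (LiOH, H2O2, THF–H2O, 0 °C) should cleave 7 to (2S)-2-(dimethoxymethyl)-5-methoxy-3,3-dimethyl-5-oxopentanoic acid F5, and Steglich coupling with EtSH (dicyclohexylcarbodiimide, 4-dimethylaminopyridine) should give 8.

Step 20. Acyl transfer from the hindered S-ethyl thioester may stall, or the vinyl ketone may be consumed by conjugate addition under the coupling conditions. The fallback builds the vinyl ketone by Mannich methylenation; it sets out from 31 and returns at 32. Me2CuLi converts 31 into methyl (4R)-4-(dimethoxymethyl)-3,3-dimethyl-5-oxohexanoate F6. Its kinetic enolate on the methyl side (LiN(iPr)2, −78 °C) is trapped with Me2N+=CH2 I− to give methyl (4R)-4-(dimethoxymethyl)-7-(dimethylamino)-3,3-dimethyl-5-oxoheptanoate F7. Methylation with MeI gives the trimethylammonium iodide of F7, F8, and NaHCO3 should eliminate it to 32.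

Further compounds
F1 | step 8 | methyl (4S)-4-(dimethoxymethyl)-3,3,5-trimethylhex-5-enoate | COC(=O)CC(C)(C)[C@@H](C(OC)OC)C(C)=C
F2 | step 8 | methyl 2-allyl-4-(dimethoxymethyl)-3,3,5-trimethylhex-5-enoate (C2 epimers) | COC(=O)C(CC=C)C(C)(C)[C@@H](C(OC)OC)C(C)=C
F3 | step 8 | methyl (5S)-5-(dimethoxymethyl)-4,6,6-trimethylcyclohex-3-ene-1-carboxylate (C1 epimers) | COC(=O)C1CC=C(C)[C@H](C(OC)OC)C1(C)C
F4 | step 8 | [(1R,5S)-5-(dimethoxymethyl)-4,6,6-trimethylcyclohex-3-en-1-yl]methanol | OC[C@@H]1CC=C(C)[C@H](C(OC)OC)C1(C)C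
F5 | step 5 | (2S)-2-(dimethoxymethyl)-5-methoxy-3,3-dimethyl-5-oxopentanoic acid | COC(=O)CC(C)(C)[C@@H](C(OC)OC)C(=O)O
F6 | step 20 | methyl (4R)-4-(dimethoxymethyl)-3,3-dimethyl-5-oxohexanoate | COC(=O)CC(C)(C)[C@H](C(OC)OC)C(C)=O
F7 | step 20 | methyl (4R)-4-(dimethoxymethyl)-7-(dimethylamino)-3,3-dimethyl-5-oxoheptanoate | COC(=O)CC(C)(C)[C@H](C(OC)OC)C(=O)CCN(C)C
F8 | step 20 | (4R)-4-(dimethoxymethyl)-7-methoxy-N,N,N,5,5-pentamethyl-3,7-dioxoheptan-1-aminium iodide | COC(=O)CC(C)(C)[C@H](C(OC)OC)C(=O)CC[N+](C)(C)C.[I-]
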